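Late in the earlier runs the electrophile is slowing: averaged over north and west, read at the same times, the fraction left goes from 61.1% at 2.50 min to 57.4% at 4.00 min. You asked for a quick number, so I reckon with what is left and not with what is made.

| flask | electrophile | nucleophile | scavenger | remark | time |
|---|---|---|---|---|---|
| north | 20 mM | 21 mM | 13 mM | run made earlier |  |
| south | 20 mM | 21 mM | 18 mM | run made earlier |  |
| west | 20 mM | 21 mM | 26 mM | run made earlier |  |
| spring | 20 mM | 21.0 mM | 16.0 mM |  | 8.0 min |
| midnight | 20 mM | 21.0 mM | 24.0 mM |  | 8.0 min |

| run | time / min | electrophile / % | target / % |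
|---|---|---|---|
| north | 0.833 | 70.9 | 30.2 |
| north | 1.50 | 64.6 | 34.3 |
| north | 2.50 | 61.3 | 39.0 |
| north | 3.00 | 59.9 | 38.7 |
| north | 4.00 | 58.4 | 41.0 |
| south | 0.333 | 82.8 | 18.1 |
| south | 1.00 | 68.7 | 31.2 |
| south | 2.00 | 62.1 | 38.0 |
| south | 3.00 | 60.4 | 40.6 |
| south | 4.00 | 57.9 | 41.4 |
| west | 0.833 | 70.8 | 30.1 |
| west | 1.50 | 64.2 | 35.1 |
| west | 2.50 | 60.9 | 39.5 |
| west | 3.00 | 59.9 | 40.4 |
| west | 4.00 | 56.4 | 42.3 |

(scatter of a reading: 0.5 percentage points)

- what is said of acid set free includes idle adduct
- what was read earlier has a scatter of 0.5 percentage points, one standard deviation
- steps under discussion: electrophile + nucleophile -> acid set free + target; nucleophile + acid set free <-> protonated nucleophile; nucleophile <-> dormant form; electrophile + acid set free <-> idle adduct; acid set free + scavenger -> scavenged by-product; acid set free + target -> side product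

* part of the electrophile that has reacted at the end, spring
* part of the electrophile that has reacted at the end, midnight
* what raising the concentration of scavenger from its lowest to its highest value here does to the part of the electrophile that has reacted (changes below 5 percentage points count as none) (it falls / no change / it rises)

Suppose each target costs one nucleophile and its acid set free ties up a second. The nucleophile is then the limiting reagent, with 21.0 mM charged against 40.0 mM needed. That gives a floor F of 47.5%, the fraction of electrophile left when the nucleophile charge is used at two per electrophile.

The gap G, fraction left minus F, reads 14 percentage points and then 9.9 points, each with the scatter of the readings, so it halves in about 3.27 min. If that halving holds to 8.0 min, I get 48.3% reacted in spring and midnight alike, a reckoning with no scavenger in it.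

Your hunch, the forecast, says 47% for spring, 48% for midnight and no change, with acid set free tying up a second nucleophile, “which caps conversion near 52%”. My figure stands 1.3 points above it for spring.

The flask gives 48.2% for spring and 49.9% for midnight; across the scavenger range the outcome is no change, a shift of 1.6 points.

    electrophile + nucleophile → acid set free + target (k = 0.638 L mol⁻¹ s⁻¹)
    nucleophile + acid set free ⇌ protonated nucleophile, settled at all times (K = 3.19 × 10⁵ L mol⁻¹)
    nucleophile ⇌ dormant form (K = 10.0, k = 0.00758 s⁻¹)
    electrophile + acid set free ⇌ idle adduct, settled at all times (K = 62.0 L mol⁻¹)
    acid set free + scavenger → scavenged by-product (k = 41.0 L mol⁻¹ s⁻¹)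
    acid set free + target → side product (k = 0.327 L mol⁻¹ s⁻¹)

At 8.0 min the electrophile left stands 4.3 points above F in spring and 2.6 points above it in midnight. F is no stop: spring left until 80.0 min holds 17.8% of electrophile. Nor is its second nucleophile simply protonated: spring at 8.00 min holds 4.74 mM of protonated nucleophile and 5.92 mM of dormant form. The answer for midnight has moved by 5 points with electrophile down at 16.3 mM. The neighbour is midnight with 5.0 mM of electrophile: there F reckons to −110%, below zero, the nucleophile covering two per electrophile 2.10 times over, and the electrophile left at 8.0 min is 23.8%.

The readings come from a simulation with constants of no real substance.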